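**Plan**

1. Retrosynthesis: the four benzyl ethers come off last; ring A is then cut at C4a–C8a and C5–C6 (reverse of a [4+2] addition, CO2 restored), which also opens ring B and leaves a 6-alkyl-4-benzyloxy-3-methoxy-2-pyrone joined through C1–C4 to a methyl ynol ether.
2. Enabling feature: ring A is a pentasubstituted benzene with three adjacent oxygens on C5, C6, C7 and one hydrogen on C8, fused to ring B at C4a–C8a, so pyrone carbons 3–6 (C6, C7, C8, C8a) and the alkyne carbons (C4a, C5) supply the whole ring with every substituent in place.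
3. Earlier cuts: the pyrone (aldol of a C1 aldehyde with the dianion of methyl 2-methoxy-3-oxobutanoate, oxidation, lactonisation); C4–C4a (alkylation of lithium methoxyacetylide); C1–C2 and C3–C4 (one-flask Michael addition/alkylation on (5S)-5-(d-menthyloxy)furan-2(5H)-one).
4. Forward order: chain C1–C4 first; lactone reduced and benzylated; ynol ether attached while C1 carries only a silyloxymethyl group (a C1 carbonyl would attack the C4 triflate and be attacked by the acetylide); pyrone built under non-acidic conditions; rings A and B closed together on heating; hydrogenolysis.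
5. Stereochemistry: C2 from addition anti to the menthyloxy group, C3 from alkylation anti to the C2 branch, C1 from the topicity of the same Michael addition (the least secure element); no later step touches them.

Key step: step 16

Remark: atoms are labelled as in the target tetralin (C1–C4, C4a, C5–C8, C8a) in every intermediate; in all open-chain intermediates the aryl group on C1 and the oxygenated one-carbon branches on C2 and C3 lie on the same side of the extended C1–C2–C3–C4 chain (this is what the SMILES encode and what becomes 1R,2S,3S); 4-methoxybenzyl chloromethyl ether is taken as a purchasable reagent.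

**Route**

Step 1
Reactants: 1 homovanillic acid [2-(4-hydroxy-3-methoxyphenyl)acetic acid]
Product: 3 2-[4-(benzyloxy)-3-methoxyphenyl]acetic acid, via benzyl 2-[4-(benzyloxy)-3-methoxyphenyl]acetate 2 (not isolated)
Conditions: BnBr (2.3 equiv), K2CO3, DMF, 60 °C; then NaOH, MeOH–H2O, 60 °C; HCl to pH 2
Reagents that add atoms: benzyl bromide, BrCc1ccccc1
Why: Williamson O-benzylation of phenoxide and carboxylate followed by saponification of the benzyl ester leaves only the phenol protected; no stereocentre is involved.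

Step 2
Reactants: 3 2-[4-(benzyloxy)-3-methoxyphenyl]acetic acid; 4 (5S)-5-[(1S,2R,5S)-2-isopropyl-5-methylcyclohexyloxy]furan-2(5H)-one [(5S)-5-(d-menthyloxy)furanone]; 5 4-methoxybenzyl chloromethyl ether
Product: 8 (2R)-2-[4-(benzyloxy)-3-methoxyphenyl]-2-{(2S,3S,4R)-2-(d-menthyloxy)-4-[(4-methoxybenzyloxy)methyl]-5-oxooxolan-3-yl}acetic acid, via dilithium enediolate 6 (not isolated), via dilithium lactone enolate 7 (not isolated)
Conditions: LiN(iPr)2 (2.1 equiv), THF, −78 to 0 °C; 4, −78 °C; 5, −78 °C; 1 M HCl, 0 °C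
Reagents that add atoms: none
Why: Tandem Michael addition–enolate alkylation: the enediolate should add to the butenolide face anti to the menthyloxy group (sets C2) through a staggered synclinal transition state with its C–H anti to the acceptor C=C and its oxygens over the lactone carbonyl, so that the aryl group ends up syn to the acetal carbon along the chain (sets C1), and the lactone enolate is then alkylated by the chloromethyl ether anti to the new C2 branch (sets C3, the new carbon being C4).

Step 3
Reactants: 8 lactone acid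
Product: 9 (3R,4S,5S)-4-{(1R)-1-[4-(benzyloxy)-3-methoxyphenyl]-2-hydroxyethyl}-5-(d-menthyloxy)-3-[(4-methoxybenzyloxy)methyl]oxolan-2-one
Conditions: BH3·SMe2, THF, 0 to 23 °C; MeOH quench
Reagents that add atoms: none
Why: Chemoselective borane reduction: the free carboxylic acid is reduced through an acyloxyborane much faster than the lactone or acetal, so only the C1 carboxyl carbon (the future C8a) goes to the alcohol level and no stereocentre is affected.

Step 4
Reactants: 9 lactone alcohol
Product: 10 (3R,4S,5S)-4-{(1R)-1-[4-(benzyloxy)-3-methoxyphenyl]-2-[(triisopropylsilyl)oxy]ethyl}-5-(d-menthyloxy)-3-[(4-methoxybenzyloxy)methyl]oxolan-2-one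
Conditions: iPr3SiOTf, 2,6-lutidine, CH2Cl2, −78 °C
Reagents that add atoms: triisopropylsilyl trifluoromethanesulfonate, CC(C)[Si](OS(=O)(=O)C(F)(F)F)(C(C)C)C(C)C
Why: Silylation of the primary alcohol with a silyl triflate and a hindered pyridine is fast at low temperature and avoids basic conditions under which the hydroxyl could attack the lactone.

Step 5
Reactants: 10 silyl-protected lactone
Product: 11 2-{1-[4-(benzyloxy)-3-methoxyphenyl]-2-[(triisopropylsilyl)oxy]ethyl}-3-[(4-methoxybenzyloxy)methyl]butane-1,4-diol (C1–C3 all-syn)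
Conditions: LiAlH4, THF, 0 °C; aqueous NaOH work-up
Reagents that add atoms: none
Why: Hydride reduction of the acylal-type lactone: the carbonyl carbon becomes the C3 hydroxymethyl group, the liberated hemiacetal loses menthol to give an aldehyde that is reduced at once to the C2 hydroxymethyl group, and the silyl ether, the 4-methoxybenzyl ether and the three stereocentres are untouched.

Step 6
Reactants: 11 diol
Product: 12 4-[4-(benzyloxy)-3-methoxyphenyl]-2,3-bis[(benzyloxy)methyl]-1-[(4-methoxybenzyl)oxy]-5-[(triisopropylsilyl)oxy]pentane (C1–C3 all-syn)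
Conditions: NaH, BnBr, Bu4NI (cat.), THF–DMF, 0 to 23 °C
Reagents that add atoms: benzyl bromide, BrCc1ccccc1
Why: Williamson etherification of both primary alkoxides; the substrate has no carbonyl group or acidic C–H left.

Step 7
Reactants: 12 fully protected tetraol
Product: 13 4-[4-(benzyloxy)-3-methoxyphenyl]-2,3-bis[(benzyloxy)methyl]-5-[(triisopropylsilyl)oxy]pentan-1-ol (free hydroxyl on C4)
Conditions: DDQ, CH2Cl2–pH 7 phosphate buffer, 0 °C
Reagents that add atoms: none
Why: Oxidative cleavage of the electron-rich 4-methoxybenzyl ether by DDQ through a benzylic oxocarbenium ion that water hydrolyses, selective over the plain benzyl and silyl ethers.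

Step 8
Reactants: 14 chloroacetaldehyde dimethyl acetal
Product: 16 methoxyethyne as a cold THF solution, via sodium methoxyacetylide 15 (not isolated)
Conditions: NaNH2 (3 equiv), liquid NH3, −33 °C; NH3 evaporated; saturated aqueous NH4Cl, −50 °C; distilled (bp about 23 °C) into THF at −78 °C
Reagents that add atoms: none
Why: Twofold base-induced elimination (loss of HCl, then of methanol) from the α-chloro acetal gives the sodium alkynyl ether, which is protonated and distilled; this is the classical preparation of 1-alkoxyalkynes.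

Step 9
Reactants: 13 C4 alcohol; 16 methoxyethyne
Product: 19 {2-[4-(benzyloxy)-3-methoxyphenyl]-3,4-bis[(benzyloxy)methyl]-7-methoxyhept-6-yn-1-yl}oxy(triisopropyl)silane (C1–C3 all-syn), via primary triflate 17 (not isolated), via lithium methoxyacetylide 18 (not isolated)
Conditions: Tf2O, 2,6-lutidine, CH2Cl2, −78 °C; transferred cold into LiC≡COMe (16, n-BuLi, THF, −78 °C), DMPU, −78 to −20 °C
Reagents that add atoms: none
Why: SN2 alkylation of a lithium alkoxyacetylide by a primary triflate forms the C4–C4a bond; the triflate is made and used cold so that neighbouring ether oxygens cannot displace it, and the substrate has no carbonyl group or acidic C–H to compete.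

Step 10
Reactants: 19 silyl-protected ynol ether
Product: 20 2-[4-(benzyloxy)-3-methoxyphenyl]-3,4-bis[(benzyloxy)methyl]-7-methoxyhept-6-yn-1-ol (C1–C3 all-syn)
Conditions: Bu4NF, THF, 0 to 23 °C
Reagents that add atoms: none
Why: Fluoride-induced Si–O cleavage under basic, non-acidic conditions that leave the ynol ether and the benzyl ethers intact.

Step 11
Reactants: 20 primary alcohol
Product: 21 2-[4-(benzyloxy)-3-methoxyphenyl]-3,4-bis[(benzyloxy)methyl]-7-methoxyhept-6-ynal (C1–C3 all-syn; used crude)
Conditions: Dess–Martin periodinane, pyridine, CH2Cl2, 0 °C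
Reagents that add atoms: none
Why: Dess–Martin oxidation of the primary alcohol to the aldehyde; pyridine buffers the acetic acid so the ynol ether should survive, and the α-aryl centre C1 should not epimerise if the crude aldehyde is used at once.

Step 12
Reactants: 22 methyl methoxyacetate; 23 acetyl chloride
Product: 25 methyl 2-methoxy-3-oxobutanoate (racemic), via lithium enolate 24 (not isolated)
Conditions: 22 (2.0 equiv), LiN(iPr)2 (2.0 equiv), THF, −78 °C; 23 (1.0 equiv), −78 °C; aqueous NH4Cl
Reagents that add atoms: none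
Why: Claisen-type C-acylation of the ester lithium enolate by the acid chloride, the second equivalent of enolate deprotonating the more acidic β-keto ester to prevent double acylation; the methoxy-bearing centre is racemic and is lost in step 15.

Step 13
Reactants: 21 aldehyde; 25 methyl 2-methoxy-3-oxobutanoate
Product: 27 methyl 6-[4-(benzyloxy)-3-methoxyphenyl]-7,8-bis[(benzyloxy)methyl]-5-hydroxy-2,11-dimethoxy-3-oxoundec-10-ynoate (mixture at the carbinol and methoxy-bearing carbons), via sodium lithium dianion 26 (not isolated)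
Conditions: 25 (1.6 equiv), NaH then n-BuLi, THF, 0 °C; 21, −78 °C; saturated aqueous NH4Cl
Reagents that add atoms: none
Why: Aldol addition of the 1,3-dicarbonyl dianion through its terminal carbon to the aldehyde at −78 °C, faster than enolisation of the α-aryl aldehyde so that C1 is kept; the two new centres form as mixtures and are both removed in steps 14 and 15.

Step 14
Reactants: 27 aldol
Product: 28 methyl 6-[4-(benzyloxy)-3-methoxyphenyl]-7,8-bis[(benzyloxy)methyl]-2,11-dimethoxy-3,5-dioxoundec-10-ynoate (largely enolised)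
Conditions: Dess–Martin periodinane (1.2 equiv), pyridine, CH2Cl2, 0 °C
Reagents that add atoms: none
Why: Dess–Martin oxidation of the β-hydroxy ketone to the 1,3-diketone under the same buffered conditions that protect the ynol ether.

Step 15
Reactants: 28 3,5-diketo ester
Product: 30 4-(benzyloxy)-6-{1-[4-(benzyloxy)-3-methoxyphenyl]-2,3-bis[(benzyloxy)methyl]-6-methoxyhex-5-yn-1-yl}-3-methoxy-2H-pyran-2-one (C1–C3 all-syn), via 4-hydroxy-2-pyrone 29 (not isolated)
Conditions: DBU (1.2 equiv), toluene, 23 °C; then BnBr, MeCN, 23 °C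
Reagents that add atoms: benzyl bromide, BrCc1ccccc1
Why: Base-mediated lactonisation of the 3,5-diketo ester (enol oxygen of the C5 ketone onto the ester, loss of methanol) gives the 4-hydroxy-2-pyrone as its amidinium salt, which is O-benzylated in the same flask so that the acidic hydroxypyrone never meets the ynol ether; pyrone C3 is blocked by methoxy, so alkylation goes to oxygen.

Step 16
Reactants: 30 pyrone ynol ether
Product: 32 (1R,2S,3S)-7-(benzyloxy)-1-[4-(benzyloxy)-3-methoxyphenyl]-2,3-bis[(benzyloxy)methyl]-5,6-dimethoxy-1,2,3,4-tetrahydronaphthalene, via bridged bicyclic lactone 31 (not isolated)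
Conditions: toluene (0.01 M, degassed), iPr2NEt (5 mol%), BHT (5 mol%), base-washed sealed tube, 170 °C
Reagents that add atoms: none
Why: On heating, the alkyne C4a≡C5 should add across pyrone positions 6 and 3 in a concerted intramolecular [4+2] cycloaddition to give the 2-oxabicyclo[2.2.2]octadienone 31, which loses CO2 by cycloreversion and leaves aromatic ring A. The closest known reaction type is the thermal intramolecular Diels–Alder reaction of 2-pyrones with tethered alkynes followed by CO2 extrusion. Ring B closes as a six-membered carbocycle because the four-atom tether C1–C4 allows only the union of C4a with C8a; ring A is closed by the same cycloaddition and aromatised by the cycloreversion. No stereocentre is created in the product: the two bridgehead centres of 31 vanish with CO2, and C1, C2 and C3 are not touched under neutral thermal conditions. Only regioselectivity is needed, and the tether enforces it, so the ynol-ether methoxy, the pyrone 3-methoxy and the 4-benzyloxy groups arrive at C5, C6 and C7; the methyl ynol ether has no β-hydrogen for thermal loss of an alkene, and the trace of amine guards it against acid-catalysed hydration.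

Step 17
Reactants: 32 tetra-O-benzyl ether
Product: 33 [(1R,2S,3S)-7-hydroxy-1-(4-hydroxy-3-methoxyphenyl)-3-(hydroxymethyl)-5,6-dimethoxy-1,2,3,4-tetrahydronaphthalen-2-yl]methanol (CNP0197710.1)
Conditions: H2 (1 atm), 10% Pd/C, EtOAc–MeOH, 23 °C
Reagents that add atoms: none
Why: Heterogeneous hydrogenolysis of the two phenolic and two primary benzyl ethers over palladium; the arenes, the methyl ethers and the three stereocentres are inert.

**Compound list**

1 | homovanillic acid, 2-(4-hydroxy-3-methoxyphenyl)acetic acid | COc1cc(CC(=O)O)ccc1O | starting material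
2 | benzyl 2-[4-(benzyloxy)-3-methoxyphenyl]acetate | COc1cc(CC(=O)OCc2ccccc2)ccc1OCc1ccccc1 | intermediate
3 | 2-[4-(benzyloxy)-3-methoxyphenyl]acetic acid | COc1cc(CC(=O)O)ccc1OCc1ccccc1 | intermediate
4 | (5S)-5-[(1S,2R,5S)-2-isopropyl-5-methylcyclohexyloxy]furan-2(5H)-one | O=C1C=C[C@@H](O[C@H]2C[C@@H](C)CC[C@@H]2C(C)C)O1 | starting material
5 | 4-methoxybenzyl chloromethyl ether | COc1ccc(COCCl)cc1 | starting material
6 | dilithium enediolate of 3 | COc1cc(C=C([O-])[O-])ccc1OCc1ccccc1.[Li+].[Li+] | intermediate
7 | dilithium lactone enolate carboxylate (Michael adduct of 6 and 4) | COc1cc([C@@H]([C@@H]2[C@@H](O[C@H]3C[C@@H](C)CC[C@@H]3C(C)C)OC([O-])=C2)C(=O)[O-])ccc1OCc1ccccc1.[Li+].[Li+] | intermediate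
8 | (2R)-2-[4-(benzyloxy)-3-methoxyphenyl]-2-{(2S,3S,4R)-2-(d-menthyloxy)-4-[(4-methoxybenzyloxy)methyl]-5-oxooxolan-3-yl}acetic acid | COc1cc([C@@H]([C@@H]2[C@@H](O[C@H]3C[C@@H](C)CC[C@@H]3C(C)C)OC(=O)[C@H]2COCc2ccc(OC)cc2)C(=O)O)ccc1OCc1ccccc1 | intermediate
9 | (3R,4S,5S)-4-{(1R)-1-[4-(benzyloxy)-3-methoxyphenyl]-2-hydroxyethyl}-5-(d-menthyloxy)-3-[(4-methoxybenzyloxy)methyl]oxolan-2-one | COc1cc([C@@H]([C@@H]2[C@@H](O[C@H]3C[C@@H](C)CC[C@@H]3C(C)C)OC(=O)[C@H]2COCc2ccc(OC)cc2)CO)ccc1OCc1ccccc1 | intermediate
10 | triisopropylsilyl ether of 9 | COc1cc([C@@H]([C@@H]2[C@@H](O[C@H]3C[C@@H](C)CC[C@@H]3C(C)C)OC(=O)[C@H]2COCc2ccc(OC)cc2)CO[Si](C(C)C)(C(C)C)C(C)C)ccc1OCc1ccccc1 | intermediate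
11 | 2-{1-[4-(benzyloxy)-3-methoxyphenyl]-2-[(triisopropylsilyl)oxy]ethyl}-3-[(4-methoxybenzyloxy)methyl]butane-1,4-diol | COc1cc([C@@H]([C@H](CO)[C@@H](CO)COCc2ccc(OC)cc2)CO[Si](C(C)C)(C(C)C)C(C)C)ccc1OCc1ccccc1 | intermediate
12 | 4-[4-(benzyloxy)-3-methoxyphenyl]-2,3-bis[(benzyloxy)methyl]-1-[(4-methoxybenzyl)oxy]-5-[(triisopropylsilyl)oxy]pentane | COc1cc([C@@H]([C@H](COCc2ccccc2)[C@@H](COCc2ccccc2)COCc2ccc(OC)cc2)CO[Si](C(C)C)(C(C)C)C(C)C)ccc1OCc1ccccc1 | intermediate
13 | 4-[4-(benzyloxy)-3-methoxyphenyl]-2,3-bis[(benzyloxy)methyl]-5-[(triisopropylsilyl)oxy]pentan-1-ol | COc1cc([C@@H]([C@H](COCc2ccccc2)[C@@H](COCc2ccccc2)CO)CO[Si](C(C)C)(C(C)C)C(C)C)ccc1OCc1ccccc1 | intermediate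
14 | chloroacetaldehyde dimethyl acetal | COC(CCl)OC | starting material
15 | sodium methoxyacetylide | COC#[C-].[Na+] | intermediate
16 | methoxyethyne | COC#C | intermediate
17 | trifluoromethanesulfonate of 13 | COc1cc([C@@H]([C@H](COCc2ccccc2)[C@@H](COCc2ccccc2)COS(=O)(=O)C(F)(F)F)CO[Si](C(C)C)(C(C)C)C(C)C)ccc1OCc1ccccc1 | intermediate
18 | lithium methoxyacetylide | COC#[C-].[Li+] | intermediate
19 | {2-[4-(benzyloxy)-3-methoxyphenyl]-3,4-bis[(benzyloxy)methyl]-7-methoxyhept-6-yn-1-yl}oxy(triisopropyl)silane | COc1cc([C@@H]([C@H](COCc2ccccc2)[C@@H](COCc2ccccc2)CC#COC)CO[Si](C(C)C)(C(C)C)C(C)C)ccc1OCc1ccccc1 | intermediate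
20 | 2-[4-(benzyloxy)-3-methoxyphenyl]-3,4-bis[(benzyloxy)methyl]-7-methoxyhept-6-yn-1-ol | COc1cc([C@@H]([C@H](COCc2ccccc2)[C@@H](COCc2ccccc2)CC#COC)CO)ccc1OCc1ccccc1 | intermediate
21 | 2-[4-(benzyloxy)-3-methoxyphenyl]-3,4-bis[(benzyloxy)methyl]-7-methoxyhept-6-ynal | COc1cc([C@@H]([C@H](COCc2ccccc2)[C@@H](COCc2ccccc2)CC#COC)C=O)ccc1OCc1ccccc1 | intermediate
22 | methyl methoxyacetate | COCC(=O)OC | starting material
23 | acetyl chloride | CC(=O)Cl | starting material
24 | lithium enolate of methyl methoxyacetate | COC=C([O-])OC.[Li+] | intermediate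
25 | methyl 2-methoxy-3-oxobutanoate (racemic) | COC(C(C)=O)C(=O)OC | intermediate
26 | sodium lithium dianion of 25 | C=C([O-])C(OC)=C([O-])OC.[Na+].[Li+] | intermediate
27 | methyl 6-[4-(benzyloxy)-3-methoxyphenyl]-7,8-bis[(benzyloxy)methyl]-5-hydroxy-2,11-dimethoxy-3-oxoundec-10-ynoate (mixture at C2 and C5 of the chain) | COc1cc([C@@H]([C@H](COCc2ccccc2)[C@@H](COCc2ccccc2)CC#COC)C(O)CC(=O)C(OC)C(=O)OC)ccc1OCc1ccccc1 | intermediate
28 | methyl 6-[4-(benzyloxy)-3-methoxyphenyl]-7,8-bis[(benzyloxy)methyl]-2,11-dimethoxy-3,5-dioxoundec-10-ynoate | COc1cc([C@@H]([C@H](COCc2ccccc2)[C@@H](COCc2ccccc2)CC#COC)C(=O)CC(=O)C(OC)C(=O)OC)ccc1OCc1ccccc1 | intermediate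
29 | 6-{1-[4-(benzyloxy)-3-methoxyphenyl]-2,3-bis[(benzyloxy)methyl]-6-methoxyhex-5-yn-1-yl}-4-hydroxy-3-methoxy-2H-pyran-2-one (present as its DBU salt) | COc1cc([C@@H]([C@H](COCc2ccccc2)[C@@H](COCc2ccccc2)CC#COC)C2=CC(O)=C(OC)C(=O)O2)ccc1OCc1ccccc1 | intermediate
30 | 4-(benzyloxy)-6-{1-[4-(benzyloxy)-3-methoxyphenyl]-2,3-bis[(benzyloxy)methyl]-6-methoxyhex-5-yn-1-yl}-3-methoxy-2H-pyran-2-one | COc1cc([C@@H]([C@H](COCc2ccccc2)[C@@H](COCc2ccccc2)CC#COC)C2=CC(OCc3ccccc3)=C(OC)C(=O)O2)ccc1OCc1ccccc1 | intermediate
31 | bridged lactone (2-oxabicyclo[2.2.2]octa-5,7-dien-3-one fused to ring B across C4a–C8a; either bridgehead configuration) | COc1cc([C@@H]2C34C=C(OCc5ccccc5)C(OC)(C(=O)O3)C(OC)=C4C[C@H](COCc3ccccc3)[C@H]2COCc2ccccc2)ccc1OCc1ccccc1 | intermediate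
32 | (1R,2S,3S)-7-(benzyloxy)-1-[4-(benzyloxy)-3-methoxyphenyl]-2,3-bis[(benzyloxy)methyl]-5,6-dimethoxy-1,2,3,4-tetrahydronaphthalene | COc1cc([C@@H]2c3cc(OCc4ccccc4)c(OC)c(OC)c3C[C@H](COCc3ccccc3)[C@H]2COCc2ccccc2)ccc1OCc1ccccc1 | intermediate
33 | [(1R,2S,3S)-7-hydroxy-1-(4-hydroxy-3-methoxyphenyl)-3-(hydroxymethyl)-5,6-dimethoxy-1,2,3,4-tetrahydronaphthalen-2-yl]methanol | COc1cc([C@@H]2c3cc(O)c(OC)c(OC)c3C[C@H](CO)[C@H]2CO)ccc1O | target

**Totals and risks**

Total step count: 17 (15 on the main line plus the two reagent preparations, steps 8 and 12).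
Longest linear sequence: 15 steps from homovanillic acid (steps 1–7, 9–11, 13–17).

Steps most likely to fail:

Step 2. The two faces of the enediolate may add with little discrimination, so that C1 forms as a mixture while C2 and C3 stay secure. The fallback fixes the enolate face with a covalently bound auxiliary instead of relying on transition-state topicity. It sets out from 3: coupling with (R)-4-benzyl-2-oxazolidinone (DCC, DMAP, CH2Cl2) gives the N-acyl oxazolidinone F1. Its chelated Z sodium enolate F2 (NaN(SiMe3)2, THF, −78 °C) should add to 4 from the face remote from the benzyl group and anti to the menthyloxy group, giving the lactone enolate F3. Trapping with 5 as in step 2 gives the imide F4, and LiOH/H2O2 (THF–H2O, 0 °C) cleaves the auxiliary and returns the route at acid 8.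

Step 9. The oxygen of the C2 benzyloxymethyl group may displace the C4 triflate intramolecularly (tetrahydrofuran formation with loss of the benzyl group), or elimination may occur, faster than the acetylide substitutes at the β-branched carbon. The fallback sets out from 13 and replaces the sulfonate made in situ by the isolable primary iodide F5 (I2, PPh3, imidazole, toluene), which is far less prone to ether participation. F5 is alkylated in liquid NH3–THF with sodium methoxyacetylide 15, generated directly from 14 and NaNH2 without isolating 16 (the classical one-flask route to 1-alkoxyalk-1-ynes). This comes back to the route at 19.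

Step 16. The cycloaddition joins two electron-rich partners and may be sluggish, so that thermal or acid-catalysed decomposition of the ynol ether competes. The fallback changes the activating group on the diene. It sets out from 28: lactonisation with DBU as in step 15 (through 29) followed by pivaloyl chloride instead of benzyl bromide gives the 4-pivaloyloxy pyrone F6, whose less donating acyloxy group should match the electron-rich alkyne and allow a lower temperature. Heating should then give, through the bridged lactone F7 and loss of CO2, the C7 pivalate tetralin F8. Methanolysis (K2CO3, MeOH) frees the C7 phenol F9, and hydrogenolysis under the conditions of step 17 comes back to the route at 33.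

**Further compounds**

F1 | step 2 | (R)-4-benzyl-3-{2-[4-(benzyloxy)-3-methoxyphenyl]acetyl}oxazolidin-2-one | COc1cc(CC(=O)N2C(=O)OC[C@H]2Cc2ccccc2)ccc1OCc1ccccc1
F2 | step 2 | sodium Z-enolate of F1 | COc1cc(/C=C(\[O-])N2C(=O)OC[C@H]2Cc2ccccc2)ccc1OCc1ccccc1.[Na+]
F3 | step 2 | sodium lactone enolate from F2 and 4 | COc1cc([C@@H]([C@@H]2[C@@H](O[C@H]3C[C@@H](C)CC[C@@H]3C(C)C)OC([O-])=C2)C(=O)N2C(=O)OC[C@H]2Cc2ccccc2)ccc1OCc1ccccc1.[Na+]
F4 | step 2 | N-acyl oxazolidinone analogue of acid 8 | COc1cc([C@@H]([C@@H]2[C@@H](O[C@H]3C[C@@H](C)CC[C@@H]3C(C)C)OC(=O)[C@H]2COCc2ccc(OC)cc2)C(=O)N2C(=O)OC[C@H]2Cc2ccccc2)ccc1OCc1ccccc1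
F5 | step 9 | primary iodide corresponding to alcohol 13 | COc1cc([C@@H]([C@H](COCc2ccccc2)[C@@H](COCc2ccccc2)CI)CO[Si](C(C)C)(C(C)C)C(C)C)ccc1OCc1ccccc1
F6 | step 16 | 4-pivaloyloxy analogue of pyrone 30 | COc1cc([C@@H]([C@H](COCc2ccccc2)[C@@H](COCc2ccccc2)CC#COC)C2=CC(OC(=O)C(C)(C)C)=C(OC)C(=O)O2)ccc1OCc1ccccc1
F7 | step 16 | bridged lactone from F6 | COc1cc([C@@H]2C34C=C(OC(=O)C(C)(C)C)C(OC)(C(=O)O3)C(OC)=C4C[C@H](COCc3ccccc3)[C@H]2COCc2ccccc2)ccc1OCc1ccccc1
F8 | step 16 | C7 pivalate of the tri-O-benzyl tetralin | COc1cc([C@@H]2c3cc(OC(=O)C(C)(C)C)c(OC)c(OC)c3C[C@H](COCc3ccccc3)[C@H]2COCc2ccccc2)ccc1OCc1ccccc1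
F9 | step 16 | C7 phenol of the tri-O-benzyl tetralin | COc1cc([C@@H]2c3cc(O)c(OC)c(OC)c3C[C@H](COCc3ccccc3)[C@H]2COCc2ccccc2)ccc1OCc1ccccc1
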